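**Retrosynthetic overview**
- Target ⇐ desilylation ⇐ Evans–Tishchenko reduction (3-OAc, 1-OH) ⇐ ten-membered β-hydroxy ketone ⇐ intramolecular aldol (C2–C3) of a trans α-methylene-γ-lactone carrying a (Z)-enal and a methyl enone.
- That lactone ⇐ Evans–Tishchenko reduction with tiglaldehyde (8-O-tiglate, 6-OH) and lactonisation ⇐ (Z)-keto-enal ⇐ key oxidative dearomatisation of a 2,4-disubstituted furan (C3–C6 and C15 latent in the ring).
- Furan adduct ⇐ syn-selective allylboration of (E)-3-methyl-4-oxopent-2-enal (C8–C10, C1, C2, C14; itself from oxidative opening of 2,3-dimethylfuran) with a furyl 2-(methoxycarbonyl)allylboronate (C7, C11–C13).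
- Allylboronate ⇐ Morita–Baylis–Hillman reaction, acetylation and borylation from a 4-(silyloxymethyl)furfural and methyl acrylate.
- Ring order: γ-lactone first (step 9), ten-membered carbocycle last (step 10).

Assumption: locants follow germacrane numbering (C1 free carbinol, C3 acetoxy carbon, C4=C5 with C15H2OH on C4, C6 lactone carbinol, C7, C8 tigloyloxy carbon, C9=C10 with C14H3 on C10, C11=C13H2, C12 lactone carbonyl); the SMILES is read as (1S,3S,6R,7R,8R), 4Z, 9E, with an (E)-2-methylbut-2-enoate (tiglate). TBS = tert-butyldimethylsilyl. None of this has been run; selectivities are predictions from precedent.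

**Step 1**
Reactants: 1 4-bromofuran-2-carbaldehyde
Product: 2 4-(hydroxymethyl)furan-2-carbaldehyde
Conditions: Bu3SnCH2OH (1.2 equiv), Pd(PPh3)4 (5 mol%), 1,4-dioxane, 100 °C
Reagents that add atoms: (tributylstannyl)methanol, OC[Sn](CCCC)(CCCC)CCCC
Why: Stille hydroxymethylation; zerovalent palladium inserts into the C–Br bond and the CH2OH group is transferred from tin, placing C15 on the ring carbon that becomes C4 (no stereocentre).

**Step 2**
Reactants: 2 4-(hydroxymethyl)furan-2-carbaldehyde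
Product: 3 4-(TBS-oxymethyl)furan-2-carbaldehyde
Conditions: TBSCl, imidazole, DMF, 0 °C to rt
Reagents that add atoms: tert-butyldimethylsilyl chloride, CC(C)(C)[Si](C)(C)Cl
Why: Imidazole-promoted silylation of the primary alcohol; the TBS ether is meant to survive every later step and is removed last.

**Step 3**
Reactants: 3 4-(TBS-oxymethyl)furan-2-carbaldehyde; 4 methyl acrylate
Product: 5 methyl 2-{[4-(TBS-oxymethyl)furan-2-yl](hydroxy)methyl}prop-2-enoate (racemic)
Conditions: DABCO (0.5 equiv), 4 (3 equiv), MeOH, rt, 48 h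
Reagents that add atoms: none
Why: Morita–Baylis–Hillman reaction, which is fast for furfurals; the racemic carbinol (future C7) is erased in step 5.

**Step 4**
Reactants: 5 Baylis–Hillman alcohol
Product: 6 methyl 2-{(acetyloxy)[4-(TBS-oxymethyl)furan-2-yl]methyl}prop-2-enoate (racemic)
Conditions: Ac2O, pyridine, DMAP (5 mol%), CH2Cl2, 0 °C
Reagents that add atoms: acetic anhydride, CC(=O)OC(C)=O
Why: DMAP-catalysed acetylation converts the allylic alcohol into a leaving group for π-allylpalladium formation.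

**Step 5**
Reactants: 6 Baylis–Hillman acetate
Product: 7 methyl (2E)-3-[4-(TBS-oxymethyl)furan-2-yl]-2-[(4,4,5,5-tetramethyl-1,3,2-dioxaborolan-2-yl)methyl]prop-2-enoate
Conditions: B2pin2 (1.1 equiv), Pd2(dba)3 (2.5 mol%), DMSO, 50 °C
Reagents that add atoms: bis(pinacolato)diboron, CC1(C)OB(OC1(C)C)B1OC(C)(C)C(C)(C)O1
Why: Miyaura-type borylation of an allylic acetate via a π-allyl complex of zerovalent palladium (known for Baylis–Hillman acetates); boron goes to the CH2 terminus and the conjugated alkene forms with furan trans to the ester, i.e. cis to CH2B.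

**Step 6**
Reactants: 8 2,3-dimethylfuran
Product: 10 (2E)-3-methyl-4-oxopent-2-enal, via (2Z)-isomer 9 (not isolated)
Conditions: NBS (1.05 equiv), NaHCO3, acetone/H2O (10:1), −20 °C; then pyridine, rt; used as a CH2Cl2 solution
Reagents that add atoms: water, O
Why: Oxidative furan ring opening (bromination–hydrolysis) dearomatises the ring to the (Z)-ene-dicarbonyl, which pyridine isomerises by reversible conjugate addition to the more stable (E)-isomer needed for the 9E olefin.

**Step 7**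
Reactants: 7 furyl allylboronate; 10 (2E)-3-methyl-4-oxopent-2-enal
Product: 12 methyl 2-{(1R,2R,3E)-1-[4-(TBS-oxymethyl)furan-2-yl]-2-hydroxy-4-methyl-5-oxohex-3-en-1-yl}prop-2-enoate, via pinacol borate 11 (not isolated)
Conditions: (S)-TRIP [(S)-3,3′-bis(2,4,6-triisopropylphenyl)-1,1′-binaphthyl-2,2′-diyl hydrogen phosphate] (5 mol%), 4 Å MS, toluene, −30 to 0 °C; then cold aq NaHCO3
Reagents that add atoms: none
Why: Proposed new method: chiral-phosphoric-acid-catalysed allylboration of the aldehyde (closest known: phosphoric-acid-catalysed crotylboration with pinacol boronates and Brønsted-acid-accelerated additions of 2-alkoxycarbonyl allylboronates), in which the acid activates a boronate oxygen in a closed chair transition state; the furyl group cis to CH2B sits axial and gives the 7,8-syn adduct, and the (S)-acid is expected to direct attack to the Si face of the aldehyde, setting C8 (R) and C7 (R) while the ketone is untouched.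

**Step 8 (key step)**
Reactants: 12 furan adduct
Product: 13 methyl (3R,5Z)-3-[(1R,2E)-1-hydroxy-3-methyl-4-oxopent-2-en-1-yl]-2-methylidene-4,7-dioxo-6-(TBS-oxymethyl)hept-5-enoate
Conditions: NBS (1.05 equiv), NaHCO3, THF/acetone/H2O (5:4:1), −20 °C, 20 min; cold extraction, crude used at once
Reagents that add atoms: water, O
Why: Oxidative dearomatisation of the 2,4-disubstituted furan (bromination–hydrolysis ring opening) unveils in one operation the C3 aldehyde, the C6 ketone β to the 8-OH and the 4Z olefin, whose geometry is inherited from the ring; leaving out pyridine and working cold preserves the Z-isomer and C7/C8.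

**Step 9**
Reactants: 13 (Z)-keto-enal
Product: 15 (4S,5R)-3-methylidene-4-[(1R,2E)-3-methyl-4-oxo-1-(tigloyloxy)pent-2-en-1-yl]-5-[(1Z)-3-oxo-2-(TBS-oxymethyl)prop-1-en-1-yl]oxolan-2-one, via hydroxy ester 14 (not isolated)
Conditions: tiglaldehyde (6 equiv), SmI2 (20 mol%, premixed with the aldehyde), THF, −10 °C; then rt
Reagents that add atoms: (E)-2-methylbut-2-enal (tiglaldehyde), C/C=C(\C)C=O
Why: Proposed new method: Evans–Tishchenko reduction with an α,β-unsaturated aldehyde as hydride donor (closest known: samarium-catalysed Evans–Tishchenko reduction of β-hydroxy ketones with saturated and aryl aldehydes); the O8 hemiacetal of tiglaldehyde bound to trivalent samarium delivers hydride to the C6 ketone through a chair, giving the 6,8-anti monoester with tiglate on O8 and a (6R)-hydroxyl, whose samarium alkoxide closes the trans γ-lactone onto the methyl ester.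

**Step 10**
Reactants: 15 lactone enal methyl ketone
Product: 18 (3S,6R,7S,8R,4Z,9E)-3-hydroxy-1-oxo-8-(tigloyloxy)-15-(TBS-oxy)germacra-4,9,11(13)-trien-12,6-olide, via enol borinate 16 (not isolated), via boron aldolate 17 (not isolated)
Conditions: Ipc2BCl (1.5 equiv, antipode chosen for the 3S alcohol), Et3N (2 equiv), Et2O, −78 to −20 °C, slow addition of 15 (final 2 mM); pH 7 buffer/MeOH work-up
Reagents that add atoms: none
Why: Intramolecular boron aldol reaction (Paterson-type) at high dilution; the methyl ketone is the only enolisable carbonyl, the closed Zimmerman–Traxler transition state forms C2–C3 and the ten-membered ring, and the Ipc ligands of the chosen reagent are expected to direct attack to the Si face of the enal, giving 3S.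

**Step 11**
Reactants: 18 macrocyclic β-hydroxy ketone
Product: 19 (1S,3S,6R,7R,8R,4Z,9E)-3-acetoxy-1-hydroxy-8-(tigloyloxy)-15-(TBS-oxy)germacra-4,9,11(13)-trien-12,6-olide
Conditions: MeCHO (10 equiv), SmI2 (30 mol%, premixed with MeCHO), THF, −10 °C
Reagents that add atoms: acetaldehyde, CC=O
Why: Evans–Tishchenko reduction; the O3 hemiacetal of acetaldehyde on trivalent samarium transfers hydride to the C1 ketone through a chair, giving the 1,3-anti (1S) alcohol and leaving the acetate on O3 in the same operation.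

**Step 12**
Reactants: 19 silyl ether
Product: 20 (1S,3S,6R,7R,8R,4Z,9E)-3-acetoxy-1,15-dihydroxy-8-(tigloyloxy)germacra-4,9,11(13)-trien-12,6-olide (CNP0153210.7)
Conditions: HF·pyridine, pyridine, THF, 0 °C to rt
Reagents that add atoms: none
Why: Buffered fluoride cleavage of the primary TBS ether, which leaves the acetate, tiglate, allylic alcohol and α-methylene lactone intact and touches no stereocentre.

**Compound list**
1 | 4-bromofuran-2-carbaldehyde | O=Cc1cc(Br)co1 | starting material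
2 | 4-(hydroxymethyl)furan-2-carbaldehyde | O=Cc1cc(CO)co1 | intermediate
3 | 4-(TBS-oxymethyl)furan-2-carbaldehyde | O=Cc1cc(CO[Si](C)(C)C(C)(C)C)co1 | intermediate
4 | methyl acrylate | C=CC(=O)OC | starting material
5 | methyl 2-{[4-(TBS-oxymethyl)furan-2-yl](hydroxy)methyl}prop-2-enoate (racemic) | COC(=O)C(=C)C(O)c1cc(CO[Si](C)(C)C(C)(C)C)co1 | intermediate
6 | methyl 2-{(acetyloxy)[4-(TBS-oxymethyl)furan-2-yl]methyl}prop-2-enoate (racemic) | COC(=O)C(=C)C(OC(C)=O)c1cc(CO[Si](C)(C)C(C)(C)C)co1 | intermediate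
7 | methyl (2E)-3-[4-(TBS-oxymethyl)furan-2-yl]-2-[(pinacolboryl)methyl]prop-2-enoate | COC(=O)/C(CB1OC(C)(C)C(C)(C)O1)=C/c1cc(CO[Si](C)(C)C(C)(C)C)co1 | intermediate
8 | 2,3-dimethylfuran | Cc1occc1C | starting material
9 | (2Z)-3-methyl-4-oxopent-2-enal | CC(=O)/C(C)=C\C=O | intermediate (not isolated)
10 | (2E)-3-methyl-4-oxopent-2-enal | CC(=O)/C(C)=C/C=O | intermediate
11 | O8-pinacolboryl derivative of 12 | COC(=O)C(=C)[C@@H](c1cc(CO[Si](C)(C)C(C)(C)C)co1)[C@H](OB1OC(C)(C)C(C)(C)O1)/C=C(\C)C(C)=O | intermediate (not isolated)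
12 | methyl 2-{(1R,2R,3E)-1-[4-(TBS-oxymethyl)furan-2-yl]-2-hydroxy-4-methyl-5-oxohex-3-en-1-yl}prop-2-enoate | COC(=O)C(=C)[C@@H](c1cc(CO[Si](C)(C)C(C)(C)C)co1)[C@H](O)/C=C(\C)C(C)=O | intermediate
13 | methyl (3R,5Z)-3-[(1R,2E)-1-hydroxy-3-methyl-4-oxopent-2-en-1-yl]-2-methylidene-4,7-dioxo-6-(TBS-oxymethyl)hept-5-enoate | COC(=O)C(=C)[C@@H](C(=O)/C=C(/CO[Si](C)(C)C(C)(C)C)C=O)[C@H](O)/C=C(\C)C(C)=O | intermediate
14 | methyl (3S,4R,5Z)-4-hydroxy-2-methylidene-3-[(1R,2E)-3-methyl-4-oxo-1-(tigloyloxy)pent-2-en-1-yl]-7-oxo-6-(TBS-oxymethyl)hept-5-enoate | COC(=O)C(=C)[C@@H]([C@H](O)/C=C(/CO[Si](C)(C)C(C)(C)C)C=O)[C@H](OC(=O)/C(C)=C/C)/C=C(\C)C(C)=O | intermediate (not isolated)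
15 | (4S,5R)-3-methylidene-4-[(1R,2E)-3-methyl-4-oxo-1-(tigloyloxy)pent-2-en-1-yl]-5-[(1Z)-3-oxo-2-(TBS-oxymethyl)prop-1-en-1-yl]oxolan-2-one | C=C1C(=O)O[C@H](/C=C(/CO[Si](C)(C)C(C)(C)C)C=O)[C@H]1[C@H](OC(=O)/C(C)=C/C)/C=C(\C)C(C)=O | intermediate
16 | O-diisopinocampheylboryl enolate (C1=C2) of 15 (configuration of the Ipc groups not encoded in the SMILES of 16, 17, F6 and F7) | C=C1C(=O)O[C@H](/C=C(/CO[Si](C)(C)C(C)(C)C)C=O)[C@H]1[C@H](OC(=O)/C(C)=C/C)/C=C(\C)C(=C)OB(C1CC2CC(C1C)C2(C)C)C1CC2CC(C1C)C2(C)C | intermediate (not isolated)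
17 | O3-diisopinocampheylboryl aldolate of 18 | C=C1C(=O)O[C@@H]2/C=C(/CO[Si](C)(C)C(C)(C)C)[C@@H](OB(C3CC4CC(C3C)C4(C)C)C3CC4CC(C3C)C4(C)C)CC(=O)/C(C)=C/[C@@H](OC(=O)/C(C)=C/C)[C@@H]12 | intermediate (not isolated)
18 | (3S,6R,7S,8R,4Z,9E)-3-hydroxy-1-oxo-8-(tigloyloxy)-15-(TBS-oxy)germacra-4,9,11(13)-trien-12,6-olide | C=C1C(=O)O[C@@H]2/C=C(/CO[Si](C)(C)C(C)(C)C)[C@@H](O)CC(=O)/C(C)=C/[C@@H](OC(=O)/C(C)=C/C)[C@@H]12 | intermediate
19 | (1S,3S,6R,7R,8R,4Z,9E)-3-acetoxy-1-hydroxy-8-(tigloyloxy)-15-(TBS-oxy)germacra-4,9,11(13)-trien-12,6-olide | C=C1C(=O)O[C@@H]2/C=C(/CO[Si](C)(C)C(C)(C)C)[C@@H](OC(C)=O)C[C@H](O)/C(C)=C/[C@@H](OC(=O)/C(C)=C/C)[C@@H]12 | intermediate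
20 | (1S,3S,6R,7R,8R,4Z,9E)-3-acetoxy-1,15-dihydroxy-8-(tigloyloxy)germacra-4,9,11(13)-trien-12,6-olide | C=C1C(=O)O[C@@H]2/C=C(/CO)[C@@H](OC(C)=O)C[C@H](O)/C(C)=C/[C@@H](OC(=O)/C(C)=C/C)[C@@H]12 | target

**Totals and risks**
Total: 12 steps. Longest linear sequence: 11 steps (1–5, 7–12) from 4-bromofuran-2-carbaldehyde.

The three steps most likely to fail:

Step 7. The ester-deactivated allylboronate may not respond to the chiral acid (rate or ee), and 12 may lactonise at O8. The fallback moves stereocontrol onto boron. It sets out from 6: borylation with tetrahydroxydiboron (Pd2(dba)3, DMSO/MeOH) gives the allylboronic acid F1. Esterification with diisopropyl (2R,3R)-tartrate (MgSO4) gives the tartrate allylboronate F2. Its uncatalysed addition to 10 (toluene, 4 Å MS, −78 °C) passes through the same chair, with the tartrate esters differentiating the aldehyde faces, and gives the tartrate borate F3. Hydrolytic work-up comes back to the route at 12.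

Step 9. Three things can go wrong: the free 8-OH of 13 can add to the ene-dicarbonyl; the enal is an untested hydride donor; and the 6-OH/C3-aldehyde pair of 14 can close to a lactol and re-aromatise to a furan before it lactonises. The fallback protects O8 and reverses the order of the two Tishchenko events. It sets out from 12: TESCl/imidazole gives the triethylsilyl ether F4, and NBS opening as in step 8 gives the keto-enal F5. The boron aldol of step 10 then closes the carbocycle through the enol borinate F6 and the boron aldolate F7 to the β-hydroxy ketone F8. Evans–Tishchenko reduction with acetaldehyde gives the 3-acetate 1-alcohol F9; only this half reacts because O8 is silylated. PPTS/MeOH removes the TES group to give the 8-hydroxy 6-ketone F10, which has no aldehyde left and no β-ketone for the 1-OH. Evans–Tishchenko reduction with tiglaldehyde gives the 8-tiglate 6-alcohol F11, which lactonises (catalytic DBU if needed) and comes back to the route at 19.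

Step 10. Ten-membered ring closure may lose to reduction of the aldehyde by the chloroborane or to intermolecular aldol, and the macrocycle may override reagent control at C3. The fallback sets out from 15: TMSOTf/Et3N (CH2Cl2, −78 °C) gives the trimethylsilyl enol ether F12. Slow addition to BF3·OEt2 (CH2Cl2, −78 °C, 1 mM) closes the ring by an intramolecular Mukaiyama aldol through an open transition state; a chiral Lewis acid can be used if the C3 epimer prevails. Aqueous work-up comes back to the route at 18.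

**Further compounds**
F1 | step 7 | {(2E)-3-[4-(TBS-oxymethyl)furan-2-yl]-2-(methoxycarbonyl)prop-2-en-1-yl}boronic acid | COC(=O)/C(CB(O)O)=C/c1cc(CO[Si](C)(C)C(C)(C)C)co1
F2 | step 7 | diisopropyl (2R,3R)-tartrate ester of F1 | COC(=O)/C(CB1O[C@@H](C(=O)OC(C)C)[C@H](C(=O)OC(C)C)O1)=C/c1cc(CO[Si](C)(C)C(C)(C)C)co1
F3 | step 7 | O8-(tartrate-boryl) derivative of 12 | COC(=O)C(=C)[C@@H](c1cc(CO[Si](C)(C)C(C)(C)C)co1)[C@H](OB1O[C@@H](C(=O)OC(C)C)[C@H](C(=O)OC(C)C)O1)/C=C(\C)C(C)=O
F4 | step 9 | O8-triethylsilyl ether of 12 | COC(=O)C(=C)[C@@H](c1cc(CO[Si](C)(C)C(C)(C)C)co1)[C@H](O[Si](CC)(CC)CC)/C=C(\C)C(C)=O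
F5 | step 9 | O8-triethylsilyl ether of 13 | COC(=O)C(=C)[C@@H](C(=O)/C=C(/CO[Si](C)(C)C(C)(C)C)C=O)[C@H](O[Si](CC)(CC)CC)/C=C(\C)C(C)=O
F6 | step 9 | O-diisopinocampheylboryl enolate (C1=C2) of F5 | COC(=O)C(=C)[C@@H](C(=O)/C=C(/CO[Si](C)(C)C(C)(C)C)C=O)[C@H](O[Si](CC)(CC)CC)/C=C(\C)C(=C)OB(C1CC2CC(C1C)C2(C)C)C1CC2CC(C1C)C2(C)C
F7 | step 9 | O3-diisopinocampheylboryl aldolate of F8 | COC(=O)C(=C)[C@H]1C(=O)/C=C(/CO[Si](C)(C)C(C)(C)C)[C@@H](OB(C2CC3CC(C2C)C3(C)C)C2CC3CC(C2C)C3(C)C)CC(=O)/C(C)=C/[C@H]1O[Si](CC)(CC)CC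
F8 | step 9 | methyl 2-[ten-membered carbocycle]acrylate with 3-OH, 1,6-dioxo, 8-OTES, 15-OTBS, 4Z, 9E | COC(=O)C(=C)[C@H]1C(=O)/C=C(/CO[Si](C)(C)C(C)(C)C)[C@@H](O)CC(=O)/C(C)=C/[C@H]1O[Si](CC)(CC)CC
F9 | step 9 | 3-acetate 1-alcohol from F8 (6-oxo, 8-OTES) | COC(=O)C(=C)[C@H]1C(=O)/C=C(/CO[Si](C)(C)C(C)(C)C)[C@@H](OC(C)=O)C[C@H](O)/C(C)=C/[C@H]1O[Si](CC)(CC)CC
F10 | step 9 | 8-hydroxy 6-ketone from F9 | COC(=O)C(=C)[C@H]1C(=O)/C=C(/CO[Si](C)(C)C(C)(C)C)[C@@H](OC(C)=O)C[C@H](O)/C(C)=C/[C@H]1O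
F11 | step 9 | 8-tiglate 6-alcohol methyl ester (seco-lactone of 19) | COC(=O)C(=C)[C@H]1[C@H](O)/C=C(/CO[Si](C)(C)C(C)(C)C)[C@@H](OC(C)=O)C[C@H](O)/C(C)=C/[C@H]1OC(=O)/C(C)=C/C
F12 | step 10 | trimethylsilyl enol ether (C1=C2) of 15 | C=C1C(=O)O[C@H](/C=C(/CO[Si](C)(C)C(C)(C)C)C=O)[C@H]1[C@H](OC(=O)/C(C)=C/C)/C=C(\C)C(=C)O[Si](C)(C)C
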